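4 questions are put to the flasks below, and their answers set the temperature of your next run.

    starting material + free catalyst ⇌ catalyst intermediate A (K1 = 470 L mol⁻¹, k1 = 78 L mol⁻¹ s⁻¹, Ea1 = 40.0 kJ mol⁻¹, ΔH1 = −23.0 kJ mol⁻¹)
    catalyst intermediate A → free catalyst + target (k2 = 22 s⁻¹, Ea2 = 65.0 kJ mol⁻¹)
    second substrate + free catalyst ⇌ catalyst intermediate B (K3 = 23 L mol⁻¹, k3 = 860 L mol⁻¹ s⁻¹, Ea3 = 41.0 kJ mol⁻¹, ΔH3 = −29.0 kJ mol⁻¹)
    catalyst intermediate B → free catalyst + second product (k4 = 1.2 s⁻¹, Ea4 = 65.0 kJ mol⁻¹)
    solid substrate ⇌ starting material, rate k5*(cs5 - [starting material]) while solid is left; crystals form when [starting material] > cs5 (cs5 = 12 mM, k5 = 0.83 s⁻¹)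
    starting material + protic impurity → quenched substrate (k6 = 8.4 L mol⁻¹ s⁻¹, Ea6 = 43.0 kJ mol⁻¹)
    (constants at 0 °C)

| setting | Monday's | Saturday's | Tuesday's |
|---|---|---|---|
| solid substrate | 20 mM | 20 mM | 20 mM |
| second substrate | 40.0 mM | 40.0 mM | 40.0 mM |
| protic impurity | 4.00 mM | 4.00 mM | 4.00 mM |
| free catalyst | 1.0 mM | 1.0 mM | 1.0 mM |
| temperature | 30 °C | −30 °C | 0 °C |
| time | 40 s | 40 s | 40 s |

- solid substrate is a solid; its amount is given per volume of the solution
- constants are those at 0 °C; use the activation energies and enthalpies for any other temperature
- at the start none of the solid substrate is in solution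
- what has only dissolved of solid substrate counts as not reacted

- the best flask by amount of target, in percent of the solid substrate charged; "all alike" if 1.5 percentage points covers them all (Monday's / Saturday's / Tuesday's / all alike)
- amount of target at the end, in percent of the solid substrate charged, Monday's
- amount of target at the end, in percent of the solid substrate charged, Saturday's
- amount of target at the end, in percent of the solid substrate charged, Tuesday's

The charges and the time are the same in each flask, so you are choosing a temperature. I reckon one thing for each flask: the capture time, the average time a molecule of dissolved starting material waits before free catalyst takes it. It is a pseudo-first-order time, with second substrate held at its charge and catalyst intermediate A left out of the catalyst balance: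

capture time = (1 + K × second substrate) / (k × catalyst charged)

Here K is the equilibrium constant for binding second substrate and k is the rate constant for binding starting material, both at the flask's temperature.

Monday's: 2.83 s

Tuesday's: 24.6 s

Saturday's: 613 s

With Tuesday's constants, catalyst intermediate A goes on to target at 22 s⁻¹, faster than it falls back at 0.166 s⁻¹. So I count a capture as target. Catalyst intermediate B falls back at 37.4 s⁻¹, faster than it goes on at 1.2 s⁻¹, so I take its binding as an equilibrium.

Monday's capture time is much shorter than the 40 s run, and Tuesday's fits into the run only 1.63 times. Saturday's is far longer than the run. There, catalyst intermediate B is the resting state, and the solution approaches saturation with a time constant of about 1.20 s, so I count starting material at its solubility while solid is left: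

target on Saturday's = 12 mM × 40 s / 613 s = 0.782 mM, or 3.91% of the solid charged

The protic impurity also takes starting material, so for the warmer flasks I commit to an order, not a yield: Monday's first, then Tuesday's, then Saturday's.

The forecast names Monday's, with 82% for Monday's, 68% for Tuesday's and 3.6% for Saturday's, a little below my Saturday's figure. Of the cold flask it says: “Catalyst is tied up as B”.

Monday's gave 81.9% of target, Tuesday's 67.6% and Saturday's 3.72%, so Monday's is the best flask, as forecast, and your next run stays at 30 °C. Saturday's flask still held 30.1% of the charge as solid at 40.0 s. Counting starting material at its solubility throughout, the capture time of 613 s gives 39.1% of target for Saturday's flask at 400 s. Left that long, Saturday's flask gave 40.3%, with solid substrate at 0% and starting material at 40.1% of the charge.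

(All constants are made up; the flask was simulated.)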